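The runs stem from a simulated flask with constants of no real substance.

How does the excess of left-handed product over right-handed product, e = (P − Q)/(P + Q), rank across flasks that differ in their reagent, with P and Q the two products as fractions of the whole charge?

1. ranking by excess of left-handed product over right-handed product, from high to low, at 3.0 min (Wednesday's / Sunday's / Monday's / Friday's / Saturday's)
2. the excess of left-handed product over right-handed product of the flask you put first, at 3.0 min
3. the excess of left-handed product over right-handed product of the flask you put last, at 3.0 min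

| flask | left-handed substrate | right-handed substrate | reagent | temperature | remark | time |
|---|---|---|---|---|---|---|
| grey | 0.10 M | 0.10 M | 0.18 M | −35 °C | run made earlier |  |
| ochre | 0.10 M | 0.10 M | 1.1 M | −20 °C | run made earlier |  |
| Wednesday's | 0.10 M | 0.10 M | 0.300 M | −20 °C |  | 3.0 min |
| Sunday's | 0.10 M | 0.10 M | 0.800 M | −20 °C |  | 3.0 min |
| Monday's | 0.10 M | 0.10 M | 0.120 M | −20 °C |  | 3.0 min |
| Friday's | 0.10 M | 0.10 M | 0.200 M | −20 °C |  | 3.0 min |
| Saturday's | 0.10 M | 0.10 M | 0.400 M | −20 °C |  | 3.0 min |

| run | time / min | left-handed product / % | right-handed product / % |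
|---|---|---|---|
| grey | 0.833 | 4.8 | 2.0 |
| grey | 2.00 | 9.9 | 4.3 |
| grey | 4.00 | 14.6 | 6.1 |
| grey | 6.00 | 17.6 | 6.3 |
| ochre | 0.250 | 31.2 | 17.1 |
| ochre | 0.500 | 37.6 | 22.8 |
| ochre | 1.33 | 43.9 | 32.3 |
| ochre | 3.00 | 49.3 | 34.9 |

(each reading ± 1 percentage point)

- reagent is single-handed; left-handed substrate and right-handed substrate are mirror images of each other, charged as a racemate, each of them at the stated concentration
- the handed part of reagent does not stay in what it makes, so the products of the two hands are mirror images too

The ochre run looks contradictory. Its first reading has P/Q = 1.82 and its last 1.41, as if the reagent were losing its preference, yet the reagent is the same throughout.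

Each substrate is half of the charge, so 1 − 2P and 1 − 2Q are the shares of each hand that have not become product. If each hand leaves its substrate by the reagent and by no other road, the reagent's history over time cancels in the selectivity factor s = ln(1 − 2P)/ln(1 − 2Q), and s = 1 is the zero of the scale, no preference.

The first three ochre readings give 2.34, 2.29 and 2.03, so s = 2.22 as a reading. The last ochre reading is set aside: its 1 − 2P is 1.40 %, while P itself scatters by 1 percentage point, so its logarithm bears no weight. The falling P/Q is then read as P nearing its cap, at 49.3 % in the last ochre reading.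

At fixed s, Q follows from P: Q = (1 − (1 − 2P)^(1/s))/2. The excess starts near (s − 1)/(s + 1) = 37.8 % and falls as P grows. This reckoning therefore expects the excess to fall as reagent rises, provided P climbs with reagent.

The forecast ranks Monday's > Friday's > Wednesday's > Saturday's > Sunday's, with 32 % first and 18 % last, on the ground that “More reagent means more conversion, so lower ee.”

The flasks give Monday's > Friday's > Wednesday's > Saturday's > Sunday's, with 36.5 % first and 19.5 % last, so the forecast stands. Its ranking rests on P climbing with reagent, and at 3.00 min Monday's holds 13.9 % against Sunday's 44.5 %; a run reversing those two would undo it. Monday's also holds 20.2 % as achiral form and 29.0 % as waste, so the condition set on s does not hold there and s serves as a ratio read from the ochre run; put to use on Monday's, it turns that P into Q = 6.81 % and e = 34.2 %.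

    reagent ⇌ dormant form (K = 3.60, k = 0.0170 s⁻¹, Ea = 69.0 kJ mol⁻¹, ΔH = −90.0 kJ mol⁻¹)
    reagent + right-handed substrate → right-handed product (k = 0.0320 M⁻¹ s⁻¹, Ea = 58.0 kJ mol⁻¹)
    reagent + left-handed substrate → left-handed product (k = 0.0750 M⁻¹ s⁻¹, Ea = 55.0 kJ mol⁻¹)
    achiral form → waste (k = 0.00730 s⁻¹, Ea = 66.0 kJ mol⁻¹)
    left-handed substrate ⇌ achiral form (K = 1.70, k = 0.0120 s⁻¹, Ea = 62.0 kJ mol⁻¹, ΔH = 32.0 kJ mol⁻¹)
    right-handed substrate ⇌ achiral form (K = 1.70, k = 0.0120 s⁻¹, Ea = 62.0 kJ mol⁻¹, ΔH = 32.0 kJ mol⁻¹)
    (constants at −20 °C)

In a flask like Monday's but with 0.30 M of reagent, P = 28.1 % and s give Q = 15.6 % and e = 28.6 %. The computed flask holds Q = 14.7 % and e = 31.2 %.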